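## Retrosynthetic overview

1. The target is released by two acid/fluoride deprotections from a protected dimer, which is cut at the ester between the C1 carboxyl of O-silyl hymeglusin and the C12 hydroxyl of a (12S,13S)-anti-aldol diester (Yamaguchi esterification).
2. Both halves come from one aldehyde (C1–C12 chain, 2E,4E-dienoate, 7R). The two antipodal head groups are set by the two enantiomers of one rhodium catalyst: a borylative aldol with tert-butyl acrylate (open chain) and a borylative aldol–lactonisation with phenyl acrylate (proposed new chemistry). C–B oxidation then gives the CH2OH groups.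
3. The aldehyde comes from cross-metathesis and enal reduction of a triene ester, itself made by Zr-catalysed carboalumination/Pd coupling of the (R)-citronellal-derived enyne with the (E)-enol tosylate of tert-butyl acetoacetate.
4. Ring order: the only ring, the oxetan-2-one of the hymeglusin half, is closed in the new step 9 before fragment union and carried intact to the end.

Assumption 1: the seco-acid half of the given SMILES is read as S at both the acyloxy carbon and the α-carbon (anti, antipodal to the (2R,3R)-β-lactone head of the other half); both halves are 7R and 2E,4E.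

Assumption 2: the catalyst enantiomer of step 6 is chosen to give the (12S,13S) adduct, and the other is taken to serve for step 9. Phebox = 2,6-bis(4-isopropyl-4,5-dihydro-1,3-oxazol-2-yl)phenyl.

## Route

Step 1
Reactants: 1 tert-butyl acetoacetate
Product: 2 tert-butyl (2E)-3-{[(4-methylphenyl)sulfonyl]oxy}but-2-enoate
Conditions: TsCl (1.5 equiv), N-methylimidazole (1.5 equiv), Et3N (1.5 equiv), MeCN, 0 °C
Reagents that add atoms: p-toluenesulfonyl chloride, Cc1ccc(cc1)S(=O)(=O)Cl
Why: O-sulfonylation of the non-chelated amine enolate by the N-sulfonylimidazolium salt gives the (E)-enol tosylate (OTs trans to the ester), the geometry later transferred to C2=C3.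

Step 2
Reactants: 3 (R)-citronellal
Product: 4 (4R)-4,8-dimethylnon-7-en-1-yne
Conditions: dimethyl (1-diazo-2-oxopropyl)phosphonate (1.3 equiv), K2CO3 (2 equiv), MeOH, 0 °C to rt
Reagents that add atoms: dimethyl (1-diazo-2-oxopropyl)phosphonate, COP(=O)(OC)C(=[N+]=[N-])C(C)=O (supplies the terminal alkyne carbon)
Why: Ohira–Bestmann (Seyferth–Gilbert) homologation turns the aldehyde into the terminal alkyne without touching the β-stereocentre, which becomes C7 (R) of both halves.

Step 3
Reactants: 4 (4R)-4,8-dimethylnon-7-en-1-yne; 2 tert-butyl (2E)-3-(tosyloxy)but-2-enoate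
Product: 6 tert-butyl (2E,4E,7R)-3,5,7,11-tetramethyldodeca-2,4,10-trienoate, via alkenylalane 5 (not isolated)
Conditions: Me3Al (2 equiv), Cp2ZrCl2 (20 mol %), CH2Cl2, 0 °C to rt; volatiles removed; then 2 (1.3 equiv), ZnCl2 (20 mol %), PdCl2(dppf) (5 mol %), THF, rt to 50 °C
Reagents that add atoms: trimethylaluminium, C[Al](C)C (CH3 to C5; the AlMe2 group is in 5 only)
Why: Negishi Zr-catalysed syn-carboalumination places Me and Al cis with Al terminal (4E), and the zinc-assisted Pd-catalysed cross-coupling with the enol tosylate retains both alkene geometries to give the 2E,4E-dienoate.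

Step 4
Reactants: 6 triene ester; 7 (E)-but-2-enal (crotonaldehyde, 5 equiv)
Product: 8 tert-butyl (2E,4E,7R,10E)-3,5,7-trimethyl-12-oxododeca-2,4,10-trienoate
Conditions: second-generation Hoveyda–Grubbs catalyst RuCl2(1,3-dimesitylimidazolidin-2-ylidene)(=CH-C6H4-2-OiPr) (5 mol %), CH2Cl2, 40 °C
Reagents that add atoms: none
Why: Olefin cross-metathesis exchanges the isopropylidene terminus for the formylvinyl group (2-methylbut-2-ene is lost), while the trisubstituted conjugated dienoate is too hindered and electron-poor to enter the cycle.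

Step 5
Reactants: 8 enal
Product: 9 tert-butyl (2E,4E,7R)-3,5,7-trimethyl-12-oxododeca-2,4-dienoate
Conditions: Hantzsch ester (1.2 equiv), Bn2NH·CF3CO2H (10 mol %), THF, rt
Reagents that add atoms: none
Why: Iminium-catalysed transfer hydrogenation reduces only the enal C=C, because the dienoate ester cannot form an iminium ion.

Step 6
Reactants: 9 aldehyde; 10 tert-butyl acrylate (1.3 equiv)
Product: 12 di-tert-butyl (2E,4E,7R,12S,13S)-12-hydroxy-3,5,7-trimethyl-13-[(4,4,5,5-tetramethyl-1,3,2-dioxaborolan-2-yl)methyl]tetradeca-2,4-dienedioate, via O-boryl aldol adduct 11 (not isolated)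
Conditions: B2pin2 (1.2 equiv), Rh(iPr-Phebox)(OAc)2(H2O) (2 mol %, whichever enantiomer leads to the 12S,13S diad), NaOtBu (5 mol %), toluene, 40 °C, 9 added over 2 h; aqueous NH4Cl work-up
Reagents that add atoms: bis(pinacolato)diboron, CC1(C)OB(OC1(C)C)B1OC(C)(C)C(C)(C)O1 (one Bpin on the new CH2; the second sits on O12 in 11 only)
Why: Proposed new method: a rhodium-Phebox borylative aldol in which the Rh–Bpin species (from the acetate complex and B2pin2) adds 1,4 to the acrylate to give a β-boryl (E)-rhodium enolate, this adds to 9 through a chair transition state on the C2-symmetric pincer (anti diad, aldehyde face fixed by the oxazoline isopropyl groups, hence 12S,13S with the chosen enantiomer), and the rhodium aldolate is released by σ-bond metathesis with B2pin2, the hindered dienoate not inserting; the closest known reaction types are the anti-selective Rh-Phebox/hydrosilane reductive aldol of acrylates with aldehydes and the Rh-Phebox conjugate borylation of enoates, merged here so that boron replaces hydride.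

Step 7
Reactants: 12 hydroxy boronate
Product: 13 di-tert-butyl (2E,4E,7R,12S,13S)-12-hydroxy-13-(hydroxymethyl)-3,5,7-trimethyltetradeca-2,4-dienedioate
Conditions: NaBO3·4H2O (5 equiv), THF/H2O 1:1, rt
Reagents that add atoms: sodium perborate, [Na+].[Na+].O[B-]1(O)OO[B-](O)(O)OO1 (oxygen of the CH2OH group)
Why: Peroxide oxidation of the primary C–B bond (1,2-migration from boron to oxygen) unveils the hydroxymethyl group under mildly basic conditions that leave the tert-butyl esters and the aldol stereodiad untouched.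

Step 8
Reactants: 13 diol
Product: 14 di-tert-butyl (2E,4E,7R,12S,13S)-13-{[tert-butyl(diphenyl)silyl]oxymethyl}-12-hydroxy-3,5,7-trimethyltetradeca-2,4-dienedioate
Conditions: TBDPSCl (1.1 equiv), imidazole (2.5 equiv), CH2Cl2, 0 °C
Reagents that add atoms: tert-butyl(chloro)diphenylsilane, CC(C)(C)[Si](Cl)(c1ccccc1)c1ccccc1
Why: Silylation selects the primary over the hindered secondary hydroxyl, leaving only the C12 alcohol free for the esterification.

Step 9
Reactants: 9 aldehyde; 15 phenyl acrylate (1.3 equiv)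
Product: 16 tert-butyl (2E,4E,7R)-3,5,7-trimethyl-11-{(2R,3R)-4-oxo-3-[(4,4,5,5-tetramethyl-1,3,2-dioxaborolan-2-yl)methyl]oxetan-2-yl}undeca-2,4-dienoate
Conditions: B2pin2 (1.2 equiv), Rh(iPr-Phebox)(OAc)2(H2O) (5 mol %, the enantiomer that delivers the (2R,3R)-lactone), NaOtBu (5 mol %), toluene, 40 °C, 9 added over 2 h; aqueous NH4Cl work-up
Reagents that add atoms: bis(pinacolato)diboron, CC1(C)OB(OC1(C)C)B1OC(C)(C)C(C)(C)O1 (one Bpin on the new CH2; the other leaves on phenoxide)
Why: Proposed new method: a borylative aldol–lactonisation in which the same β-boryl rhodium enolate, now from the aryl acrylate and the antipode of the step 6 catalyst, adds anti to 9 with the opposite absolute sense, the rhodium aldolate attacks its own chelated phenyl ester (4-exo-trig acyl substitution, phenoxide leaving) to close the oxetan-2-one, and Rh–OPh plus B2pin2 regenerates Rh–Bpin; because aldol addition of late-metal enolates is reversible and only the anti aldolate cyclises without eclipsing its two substituents, the trans-(2R,3R) ring is funnelled; the closest known reaction types are the Rh-Phebox reductive aldol and the aldolate-to-β-lactone closure of phenyl ester and thioester aldolates (lithium phenyl ester enolate plus aldehyde, tandem Mukaiyama aldol–lactonisation).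

Step 10
Reactants: 16 boryl lactone
Product: 17 tert-butyl (2E,4E,7R)-11-[(2R,3R)-3-(hydroxymethyl)-4-oxooxetan-2-yl]-3,5,7-trimethylundeca-2,4-dienoate (hymeglusin tert-butyl ester)
Conditions: 30 % aq. H2O2, pH 7 phosphate buffer, THF, 0 °C to rt
Reagents that add atoms: hydrogen peroxide, OO
Why: Buffered peroxide oxidation occurs at boron with retention of the carbon skeleton, and at neutral pH the trans-disubstituted β-lactone is not opened.

Step 11
Reactants: 17 hymeglusin tert-butyl ester
Product: 18 tert-butyl (2E,4E,7R)-11-[(2R,3R)-3-{[tert-butyl(diphenyl)silyl]oxymethyl}-4-oxooxetan-2-yl]-3,5,7-trimethylundeca-2,4-dienoate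
Conditions: TBDPSCl (1.2 equiv), imidazole (2.5 equiv), CH2Cl2, 0 °C to rt
Reagents that add atoms: tert-butyl(chloro)diphenylsilane, CC(C)(C)[Si](Cl)(c1ccccc1)c1ccccc1
Why: Standard silylation of the primary alcohol with a silyl group that survives the next acidolysis.

Step 12
Reactants: 18 silyl ether tert-butyl ester
Product: 19 (2E,4E,7R)-11-[(2R,3R)-3-{[tert-butyl(diphenyl)silyl]oxymethyl}-4-oxooxetan-2-yl]-3,5,7-trimethylundeca-2,4-dienoic acid (O-TBDPS hymeglusin)
Conditions: TFA/CH2Cl2 1:4, 0 °C to rt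
Reagents that add atoms: none
Why: Acidolysis (E1 loss of isobutene) frees the dienoic acid while the β-lactone and the TBDPS ether are stable to anhydrous TFA.

Step 13
Reactants: 19 O-TBDPS hymeglusin (1.2 equiv); 14 secondary alcohol
Product: 21 protected dimer (19 esterified onto O12 of 14), via mixed anhydride 20 (not isolated)
Conditions: 2,4,6-Cl3C6H2COCl (1.3 equiv), Et3N (1.5 equiv), toluene, rt; then 14, DMAP (1.5 equiv), toluene, rt
Reagents that add atoms: 2,4,6-trichlorobenzoyl chloride, O=C(Cl)c1c(Cl)cc(Cl)cc1Cl (its atoms are in 20 only and leave again as the acid)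
Why: Yamaguchi esterification: DMAP attacks the less hindered dienoyl carbonyl of the mixed anhydride and the acylpyridinium acylates the C12 hydroxyl with retention (the C12–O bond is never broken), under amine conditions that β-lactones tolerate in Steglich-type acylations.

Step 14
Reactants: 21 protected dimer
Product: 22 bis-O-TBDPS derivative of the target (both carboxylic acids free)
Conditions: TFA/CH2Cl2 1:3, 0 °C to rt
Reagents that add atoms: none
Why: Acidolysis removes both tert-butyl esters while the two hydroxymethyl groups are still silylated, so neither acyl migration nor trifluoroacetylation can occur.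

Step 15
Reactants: 22 bis-silyl ether diacid
Product: 23 target
Conditions: HF·pyridine, pyridine, THF, 0 °C to rt
Reagents that add atoms: none
Why: Buffered fluoride cleaves both primary silyl ethers through Si–F bond formation under mildly acidic conditions that spare the β-lactone and avoid base-induced acyl migration or β-elimination of the acyloxy acid.

## Compound list

1 | tert-butyl 3-oxobutanoate (tert-butyl acetoacetate) | CC(=O)CC(=O)OC(C)(C)C | starting material
2 | tert-butyl (2E)-3-{[(4-methylphenyl)sulfonyl]oxy}but-2-enoate | C/C(OS(=O)(=O)c1ccc(C)cc1)=C\C(=O)OC(C)(C)C | intermediate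
3 | (R)-citronellal, (3R)-3,7-dimethyloct-6-enal | O=CC[C@H](C)CCC=C(C)C | starting material
4 | (4R)-4,8-dimethylnon-7-en-1-yne | C#CC[C@H](C)CCC=C(C)C | intermediate
5 | dimethyl[(1E,4R)-2,4,8-trimethylnona-1,7-dien-1-yl]alumane (not isolated) | C[Al](C)/C=C(\C)C[C@H](C)CCC=C(C)C | intermediate
6 | tert-butyl (2E,4E,7R)-3,5,7,11-tetramethyldodeca-2,4,10-trienoate | CC(=C\C(=O)OC(C)(C)C)/C=C(\C)C[C@H](C)CCC=C(C)C | intermediate
7 | (E)-but-2-enal (crotonaldehyde) | C/C=C/C=O | starting material
8 | tert-butyl (2E,4E,7R,10E)-3,5,7-trimethyl-12-oxododeca-2,4,10-trienoate | CC(=C\C(=O)OC(C)(C)C)/C=C(\C)C[C@H](C)CC/C=C/C=O | intermediate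
9 | tert-butyl (2E,4E,7R)-3,5,7-trimethyl-12-oxododeca-2,4-dienoate | CC(=C\C(=O)OC(C)(C)C)/C=C(\C)C[C@H](C)CCCCC=O | intermediate
10 | tert-butyl acrylate | C=CC(=O)OC(C)(C)C | starting material
11 | di-tert-butyl (2E,4E,7R,12S,13S)-3,5,7-trimethyl-12-[(4,4,5,5-tetramethyl-1,3,2-dioxaborolan-2-yl)oxy]-13-[(4,4,5,5-tetramethyl-1,3,2-dioxaborolan-2-yl)methyl]tetradeca-2,4-dienedioate (not isolated) | CC(=C\C(=O)OC(C)(C)C)/C=C(\C)C[C@H](C)CCCC[C@H](OB1OC(C)(C)C(C)(C)O1)[C@H](CB2OC(C)(C)C(C)(C)O2)C(=O)OC(C)(C)C | intermediate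
12 | di-tert-butyl (2E,4E,7R,12S,13S)-12-hydroxy-3,5,7-trimethyl-13-[(4,4,5,5-tetramethyl-1,3,2-dioxaborolan-2-yl)methyl]tetradeca-2,4-dienedioate | CC(=C\C(=O)OC(C)(C)C)/C=C(\C)C[C@H](C)CCCC[C@H](O)[C@H](CB1OC(C)(C)C(C)(C)O1)C(=O)OC(C)(C)C | intermediate
13 | di-tert-butyl (2E,4E,7R,12S,13S)-12-hydroxy-13-(hydroxymethyl)-3,5,7-trimethyltetradeca-2,4-dienedioate | CC(=C\C(=O)OC(C)(C)C)/C=C(\C)C[C@H](C)CCCC[C@H](O)[C@H](CO)C(=O)OC(C)(C)C | intermediate
14 | di-tert-butyl (2E,4E,7R,12S,13S)-13-{[tert-butyl(diphenyl)silyl]oxymethyl}-12-hydroxy-3,5,7-trimethyltetradeca-2,4-dienedioate | CC(=C\C(=O)OC(C)(C)C)/C=C(\C)C[C@H](C)CCCC[C@H](O)[C@H](CO[Si](c1ccccc1)(c1ccccc1)C(C)(C)C)C(=O)OC(C)(C)C | intermediate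
15 | phenyl acrylate | C=CC(=O)Oc1ccccc1 | starting material
16 | tert-butyl (2E,4E,7R)-3,5,7-trimethyl-11-{(2R,3R)-4-oxo-3-[(4,4,5,5-tetramethyl-1,3,2-dioxaborolan-2-yl)methyl]oxetan-2-yl}undeca-2,4-dienoate | CC(=C\C(=O)OC(C)(C)C)/C=C(\C)C[C@H](C)CCCC[C@H]1OC(=O)[C@@H]1CB2OC(C)(C)C(C)(C)O2 | intermediate
17 | tert-butyl (2E,4E,7R)-11-[(2R,3R)-3-(hydroxymethyl)-4-oxooxetan-2-yl]-3,5,7-trimethylundeca-2,4-dienoate | CC(=C\C(=O)OC(C)(C)C)/C=C(\C)C[C@H](C)CCCC[C@H]1OC(=O)[C@@H]1CO | intermediate
18 | tert-butyl (2E,4E,7R)-11-[(2R,3R)-3-{[tert-butyl(diphenyl)silyl]oxymethyl}-4-oxooxetan-2-yl]-3,5,7-trimethylundeca-2,4-dienoate | CC(=C\C(=O)OC(C)(C)C)/C=C(\C)C[C@H](C)CCCC[C@H]1OC(=O)[C@@H]1CO[Si](c2ccccc2)(c2ccccc2)C(C)(C)C | intermediate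
19 | (2E,4E,7R)-11-[(2R,3R)-3-{[tert-butyl(diphenyl)silyl]oxymethyl}-4-oxooxetan-2-yl]-3,5,7-trimethylundeca-2,4-dienoic acid | CC(=C\C(=O)O)/C=C(\C)C[C@H](C)CCCC[C@H]1OC(=O)[C@@H]1CO[Si](c2ccccc2)(c2ccccc2)C(C)(C)C | intermediate
20 | mixed anhydride of 19 with 2,4,6-trichlorobenzoic acid (not isolated) | CC(=C\C(=O)OC(=O)c1c(Cl)cc(Cl)cc1Cl)/C=C(\C)C[C@H](C)CCCC[C@H]2OC(=O)[C@@H]2CO[Si](c3ccccc3)(c3ccccc3)C(C)(C)C | intermediate
21 | protected dimer: 14 acylated on O12 by 19 (two tert-butyl esters, two TBDPS ethers, β-lactone) | CC(=C\C(=O)OC(C)(C)C)/C=C(\C)C[C@H](C)CCCC[C@H](OC(=O)/C=C(C)/C=C(\C)C[C@H](C)CCCC[C@H]1OC(=O)[C@@H]1CO[Si](c2ccccc2)(c2ccccc2)C(C)(C)C)[C@H](CO[Si](c3ccccc3)(c3ccccc3)C(C)(C)C)C(=O)OC(C)(C)C | intermediate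
22 | bis-O-TBDPS derivative of the target (diacid) | CC(=C\C(=O)O)/C=C(\C)C[C@H](C)CCCC[C@H](OC(=O)/C=C(C)/C=C(\C)C[C@H](C)CCCC[C@H]1OC(=O)[C@@H]1CO[Si](c2ccccc2)(c2ccccc2)C(C)(C)C)[C@H](CO[Si](c3ccccc3)(c3ccccc3)C(C)(C)C)C(=O)O | intermediate
23 | target | CC(=C\C(=O)O)/C=C(\C)C[C@H](C)CCCC[C@H](OC(=O)/C=C(C)/C=C(\C)C[C@H](C)CCCC[C@H]1OC(=O)[C@@H]1CO)[C@H](CO)C(=O)O | target

## Step count and risk

Total step count: 15.
Longest linear sequence: 11 steps (2, 3, 4, 5, 9, 10, 11, 12, 13, 14, 15 from (R)-citronellal).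

The three steps most likely to fail:

**Step 9 (proposed new step; ring closure and the 2R,3R diad).** The lactonisation may be outrun by O-borylation, and the anti/enantio control is unproven. The fallback uses known chemistry, sets out from aldehyde 9 and comes back to the route at acid 19.
- The alkaloid/LiClO4-catalysed acyl chloride–aldehyde cyclocondensation (acetyl chloride, iPr2NEt, 10 mol % O-trimethylsilylquinidine or its quinine-derived pseudoenantiomer, whichever delivers the 4R series, LiClO4, CH2Cl2/Et2O, −78 °C) gives tert-butyl (2E,4E,7R)-3,5,7-trimethyl-11-[(2R)-4-oxooxetan-2-yl]undeca-2,4-dienoate F1.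
- TFA/CH2Cl2 then frees (2E,4E,7R)-3,5,7-trimethyl-11-[(2R)-4-oxooxetan-2-yl]undeca-2,4-dienoic acid F2.
- NaN(SiMe3)2 (2.1 equiv, THF, −78 °C) forms the carboxylate/β-lactone enolate; the carboxylate keeps the dienoic acid from being deprotonated at the γ-position by this amide base. Monomeric formaldehyde adds trans to the C4 side chain (β-lactone enolate aldol) to give hymeglusin F3.
- TBDPSCl (2.2 equiv)/imidazole gives the silyl ester silyl ether, tert-butyl(diphenyl)silyl ester of O-TBDPS hymeglusin F4. Its silyl ester is hydrolysed on work-up with AcOH/THF/H2O to give 19.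

**Step 6 (proposed new step; the 12S,13S diad).** The risks are competing aldehyde borylation and insufficient anti or facial selectivity. The fallback uses known chemistry, sets out from aldehyde 9 and comes back at diol 13.
- The same cyclocondensation with the other alkaloid gives tert-butyl (2E,4E,7R)-3,5,7-trimethyl-11-[(2S)-4-oxooxetan-2-yl]undeca-2,4-dienoate F5.
- TFA/CH2Cl2 gives the corresponding acid, (2E,4E,7R)-3,5,7-trimethyl-11-[(2S)-4-oxooxetan-2-yl]undeca-2,4-dienoic acid F6.
- NaN(SiMe3)2 (2.1 equiv) and formaldehyde at −78 °C give the trans-hydroxymethyl lactone, (2E,4E,7R)-11-[(2S,3S)-3-(hydroxymethyl)-4-oxooxetan-2-yl]-3,5,7-trimethylundeca-2,4-dienoic acid F7.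
- LiOH (THF/H2O, 0 °C) opens the lactone at the acyl carbon with retention at both centres to give (2E,4E,7R,12S,13S)-12-hydroxy-13-(hydroxymethyl)-3,5,7-trimethyltetradeca-2,4-dienedioic acid F8.
- tert-Butyl 2,2,2-trichloroacetimidate (excess, CH2Cl2/cyclohexane, rt, no added acid) esterifies both carboxyl groups and leaves the hydroxyls, giving 13.

**Step 4 (cross-metathesis of a trisubstituted alkene).** Conversion may stall or crotonaldehyde may self-metathesise. The fallback sets out from triene ester 6 and comes back at enal 8, replacing metathesis by oxidative cleavage and olefination.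
- K2OsO4·2H2O (1 mol %)/N-methylmorpholine N-oxide in acetone/H2O dihydroxylates only the electron-rich isolated alkene to give tert-butyl (2E,4E,7R)-10,11-dihydroxy-3,5,7,11-tetramethyldodeca-2,4-dienoate F9 (C10 epimers, inconsequential).
- NaIO4 (THF/H2O) cleaves it to tert-butyl (2E,4E,7R)-3,5,7-trimethyl-10-oxodeca-2,4-dienoate F10.
- Wittig reaction with (triphenylphosphoranylidene)acetaldehyde (toluene, 80 °C) gives the (E)-enal 8.

Further compounds
F1 | step 9 | tert-butyl (2E,4E,7R)-3,5,7-trimethyl-11-[(2R)-4-oxooxetan-2-yl]undeca-2,4-dienoate | CC(=C\C(=O)OC(C)(C)C)/C=C(\C)C[C@H](C)CCCC[C@H]1OC(=O)C1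
F2 | step 9 | (2E,4E,7R)-3,5,7-trimethyl-11-[(2R)-4-oxooxetan-2-yl]undeca-2,4-dienoic acid | CC(=C\C(=O)O)/C=C(\C)C[C@H](C)CCCC[C@H]1OC(=O)C1
F3 | step 9 | hymeglusin, (2E,4E,7R)-11-[(2R,3R)-3-(hydroxymethyl)-4-oxooxetan-2-yl]-3,5,7-trimethylundeca-2,4-dienoic acid | CC(=C\C(=O)O)/C=C(\C)C[C@H](C)CCCC[C@H]1OC(=O)[C@@H]1CO
F4 | step 9 | tert-butyl(diphenyl)silyl ester of O-TBDPS hymeglusin | CC(=C\C(=O)O[Si](c1ccccc1)(c1ccccc1)C(C)(C)C)/C=C(\C)C[C@H](C)CCCC[C@H]2OC(=O)[C@@H]2CO[Si](c3ccccc3)(c3ccccc3)C(C)(C)C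
F5 | step 6 | tert-butyl (2E,4E,7R)-3,5,7-trimethyl-11-[(2S)-4-oxooxetan-2-yl]undeca-2,4-dienoate | CC(=C\C(=O)OC(C)(C)C)/C=C(\C)C[C@H](C)CCCC[C@@H]1OC(=O)C1
F6 | step 6 | (2E,4E,7R)-3,5,7-trimethyl-11-[(2S)-4-oxooxetan-2-yl]undeca-2,4-dienoic acid | CC(=C\C(=O)O)/C=C(\C)C[C@H](C)CCCC[C@@H]1OC(=O)C1
F7 | step 6 | (2E,4E,7R)-11-[(2S,3S)-3-(hydroxymethyl)-4-oxooxetan-2-yl]-3,5,7-trimethylundeca-2,4-dienoic acid | CC(=C\C(=O)O)/C=C(\C)C[C@H](C)CCCC[C@@H]1OC(=O)[C@H]1CO
F8 | step 6 | (2E,4E,7R,12S,13S)-12-hydroxy-13-(hydroxymethyl)-3,5,7-trimethyltetradeca-2,4-dienedioic acid | CC(=C\C(=O)O)/C=C(\C)C[C@H](C)CCCC[C@H](O)[C@H](CO)C(=O)O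
F9 | step 4 | tert-butyl (2E,4E,7R)-10,11-dihydroxy-3,5,7,11-tetramethyldodeca-2,4-dienoate | CC(=C\C(=O)OC(C)(C)C)/C=C(\C)C[C@H](C)CCC(O)C(C)(C)O
F10 | step 4 | tert-butyl (2E,4E,7R)-3,5,7-trimethyl-10-oxodeca-2,4-dienoate | CC(=C\C(=O)OC(C)(C)C)/C=C(\C)C[C@H](C)CCC=O
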